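The data are simulated for an exercise; noise was put on by code.

The ratio that mattered was left-handed to right-handed substrate: an excess of 95% means 2.56% or less.

all flasks: left-handed substrate 0.40 M; right-handed substrate 0.40 M

| charge | solid reagent | precatalyst | remark | time |
|---|---|---|---|---|
| red | 0.48 M | 2 mM | run made earlier |  |
| green | 0.48 M | 8 mM | run made earlier |  |
| flask | 0.480 M | 4.0 mM |  | 20 min |

| run | time / min | right-handed substrate / % | left-handed substrate / % | left-handed product / % |
|---|---|---|---|---|
| red | 1.00 | 50 | 40 | 4 |
| red | 3.00 | 49 | 26 | 25 |
| red | 6.00 | 46 | 16 | 39 |
| red | 8.00 | 46 | 13 | 39 |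
| red | 12.0 | 45 | 7 | 40 |
| green | 1.00 | 48 | 25 | 25 |
| green | 2.00 | 44 | 7 | 42 |
| green | 3.00 | 43 | 2 | 46 |
| green | 6.00 | 43 | 0 | 51 |
| green | 12.0 | 42 | 1 | 49 |

(scatter of a reading: 1.5 percentage points)

- whether the excess of right-handed substrate over left-handed substrate among what is left of the two reaches 95% by 20 min (yes / no)
- the highest excess of right-handed substrate over left-handed substrate among what is left of the two up to 20 min

- free catalyst is single-handed; left-handed substrate and right-handed substrate are mirror images of each other, charged as a racemate, each of them at the stated concentration
- solid, in amounts per volume of the solution: solid reagent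
- the earlier runs were read with a standard deviation of 1.5 percentage points
- at the start none of the solid reagent is in solution

So I needed the selectivity factor s, the logarithm of the fraction of left-handed substrate left over that of the right-handed. The last reading of the red run gave 18.7, a reading with its scatter. The fraction of right-handed substrate left at the wanted ratio is that ratio raised to one over s minus one. My price was 58.3%, the part of the pair that has to react before the ratio is met at that s. But the solid reagent is the limiting reagent. I reckoned that, at one per turnover, it covered 60.0% of the pair. That left a margin of 1.7 percentage points, against a scatter of 1.5 points on a reading. The flask's 4.0 mM of precatalyst lay between 2 mM and 8 mM. On that margin I said yes, narrowly.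

The forecast differed: no, with a top of 94%, “borderline, just short of 95%”.

The flask answered yes, with a top of 97.7%.

    free catalyst + left-handed substrate ⇌ catalyst intermediate A (K = 17.0 L mol⁻¹, k = 56.0 L mol⁻¹ s⁻¹)
    free catalyst + right-handed substrate ⇌ catalyst intermediate B (K = 1.10 L mol⁻¹, k = 16.0 L mol⁻¹ s⁻¹)
    partner + catalyst intermediate A → free catalyst + left-handed product (k = 23.0 L mol⁻¹ s⁻¹)
    partner + catalyst intermediate B → free catalyst + right-handed product (k = 8.70 L mol⁻¹ s⁻¹)
    precatalyst ⇌ free catalyst (K = 2.60, k = 0.00560 s⁻¹)
    solid reagent ⇌ partner, rate k6*(cs6 - [partner]) while solid is left; crystals form when [partner] > cs6 (solubility = 0.350 M, k = 0.260 s⁻¹)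
    partner + free catalyst → spent catalyst (k = 0.170 L mol⁻¹ s⁻¹)

The flask crossed 95% at 10.4 min, with 42.3% of right-handed substrate left. So it paid 56.6% of the pair, less than my price of 58.3%. The last reading of the green run also stood below that price, at 57.0% reacted, with left-handed substrate 1% against right-handed 42%.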